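**Strategy.** Ring B of the trans-decalin (C11–C16) is disconnected at C11–C12 and C13–C14, so that the C12–C13 unit arrives as a silyl enol ether. The key step is an inverse-electron-demand Diels–Alder reaction of this two-carbon unit with the cross-conjugated diene C14=C15–C16=C11 of a 2-propenylcyclohexenone that already is ring A; it closes ring B and sets C11, C13 and C14 at once. It exploits the 1,3-dioxygenated, C14-methylated ring B and the ring-A ketone at C17, which activates C11 and is locked s-trans. The precursor is an enantiopure cis-lactone-fused enone from a desymmetrised cyclohexadienone; a Diels–Alder-derived spirotetronate is attached by aldehyde addition and ring-closing metathesis.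

Key step: step 9

Locants used throughout (not IUPAC): C1–C2 ethyl; C3 ring carbon bearing it; C4 ring CH2; C5 spiro carbon; O6 lactone oxygen; C7 lactone carbonyl; C8; C9 acyl (enol) carbon; C10 quaternary decalin carbon; ring B = C11, C12, C13 (O), C14 (Me), C15 (O), C16; ring A = C10, C11, C16, C17=C18, C19; linker C20, C21=C22 (Z), C23; C24 quaternary (Me); C25=C26 (Me on C26); C27 tetronate ketone carbon.

Assumption 1: (2R,5R)-2-tert-butyl-5-methyl-1,3-dioxolan-4-one (22), the pivalaldehyde acetal of D-lactic acid, is taken as a purchasable chiral-pool reagent.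

Assumption 2: in step 5 the pseudoenantiomeric series of the cinchona catalyst (quinine- or quinidine-derived) is chosen as the one that gives the configuration drawn.

## Ring A and the decalin aldehyde

Step 1
Reactants: 1 benzoic acid
Product: 2 1-methylcyclohexa-2,5-diene-1-carboxylic acid
Conditions: Li, NH3 (l), THF, −78 °C; then MeI
Reagents that add atoms: iodomethane, CI
Why: Birch reduction gives the cross-conjugated dienolate, which MeI alkylates at the carboxyl-bearing carbon (Birch reductive alkylation), so that quaternary C10 with its methyl group and C9 is in place; no stereocentre arises.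

Step 2
Reactants: 2 1-methylcyclohexa-2,5-diene-1-carboxylic acid
Product: 3 (1-methylcyclohexa-2,5-dien-1-yl)methanol
Conditions: LiAlH4, THF, 0 °C to rt
Reagents that add atoms: none
Why: LiAlH4 reduces the carboxylic acid to the neopentyl-type primary alcohol (C9) and leaves the skipped diene untouched.

Step 3
Reactants: 3 (1-methylcyclohexa-2,5-dien-1-yl)methanol
Product: 4 methyl (1-methylcyclohexa-2,5-dien-1-yl)methyl malonate
Conditions: methyl malonyl chloride, pyridine, CH2Cl2, 0 °C
Reagents that add atoms: methyl malonyl chloride, COC(=O)CC(Cl)=O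
Why: Acylation of the primary alcohol by the acid chloride installs the malonate that serves both as tethered carbon nucleophile (C20) and as the future C21.

Step 4
Reactants: 4 methyl (1-methylcyclohexa-2,5-dien-1-yl)methyl malonate
Product: 5 methyl (1-methyl-4-oxocyclohexa-2,5-dien-1-yl)methyl malonate
Conditions: Rh2(cap)4 (1 mol%), t-BuOOH, K2CO3, CH2Cl2, rt
Reagents that add atoms: tert-butyl hydroperoxide, CC(C)(C)OO
Why: The doubly allylic CH2 (C17) has the weakest C–H bond, so the tert-butylperoxyl radical chain sustained by the dirhodium carboxamidate should oxidise it to the ketone (allylic C–H oxidation), giving the prochiral cross-conjugated dienone.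

Step 5
Reactants: 5 methyl (1-methyl-4-oxocyclohexa-2,5-dien-1-yl)methyl malonate
Product: 6 cis-fused lactone enone ester (methyl 8a-methyl-3,6-dioxo-3,4,4a,5,6,8a-hexahydro-1H-isochromene-4-carboxylate, C10 and C19 as in the target, C20 epimers)
Conditions: quinine-derived bifunctional thiourea (10 mol%), toluene, −20 °C
Reagents that add atoms: none
Why: The amine–thiourea should deprotonate the malonate and activate one of the two enantiotopic enone arms for an intramolecular Michael addition (6-exo-trig), a desymmetrisation in which the tether forces the new C19–C20 bond onto the face of C9 (cis-fused lactone) and the catalyst fixes the absolute configuration of C10 and C19.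

Step 6
Reactants: 6 cis-fused lactone enone ester
Product: 7 cis-8a-methyl-4,4a,5,8a-tetrahydro-1H-isochromene-3,6-dione (lactone enone, C10 and C19 as in the target)
Conditions: LiCl, H2O, DMSO, 140 °C
Reagents that add atoms: none
Why: Krapcho dealkoxycarbonylation: chloride demethylates the ester and the malonate-type carboxylate loses CO2 under nearly neutral conditions, which avoids a retro-Michael reaction and removes the C20 stereocentre.

Step 7
Reactants: 7 lactone enone
Product: 8 7-iodo lactone enone (iodine on C16)
Conditions: I2, pyridine, CH2Cl2, rt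
Reagents that add atoms: iodine, II
Why: α-Iodination of the enone by reversible conjugate addition of pyridine, iodination of the enolate at C16 and elimination, a reaction known for 4,4-disubstituted cyclohexenones.

Step 8
Reactants: 8 7-iodo lactone enone; 9 (E)-prop-1-enylboronic acid pinacol ester
Product: 10 7-[(E)-prop-1-enyl] lactone enone (cross-conjugated dienone, C14=C15 on C16)
Conditions: Pd(dppf)Cl2 (5 mol%), K3PO4, THF–H2O, 50 °C
Reagents that add atoms: none
Why: Suzuki–Miyaura coupling of the α-iodoenone with the alkenylboronate proceeds with retention of the (E) geometry and gives the 2-alkenyl enone.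

## Key step and completion of ring B

Step 9
Reactants: 10 7-[(E)-prop-1-enyl] lactone enone; 11 tert-butyldimethyl(vinyloxy)silane
Product: 12 tricyclic silyloxy enone (ring B closed; C11-H, C13-OTBS and C14-Me as in the target; C15=C16 conjugated to the C17 ketone)
Conditions: 11 (10 equiv), Yb(fod)3 (10 mol%), BHT, toluene, 80 °C, sealed tube
Reagents that add atoms: none
Why: The cross-conjugated diene C14=C15–C16=C11 of 10 is electron-poor because C16 carries the ring-A ketone C17, so it should undergo an inverse-electron-demand Diels–Alder reaction with the electron-rich enol ether 11; the closest known reaction type is the lanthanide-promoted [4+2] cycloaddition of 2-acyl- and 2-alkoxycarbonyl-1,3-dienes with vinyl ethers. Ring B closes in one [4+2] event as a six-membered carbocycle, the nucleophilic CH2 of 11 (C12) bonding to the enone β-carbon C11 and the oxygenated carbon C13 to C14, which gives the 1,4 relation of the silyloxy group to C16. C11 is controlled by the cis-fused lactone, which makes the face syn to the angular C10 methyl group the convex one; C14 follows from suprafacial addition to the (E)-propenyl group, which places its methyl group cis to the C11–C10 bond; C13 follows from the endo orientation of the silyloxy group. The step needs selectivity for the carbodiene over the oxadiene O=C17–C16=C11, which is secured because the ring holds this enone s-trans, and over self-dimerisation, which the excess of 11 and the hindered C11 terminus should suppress.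

Step 10
Reactants: 12 tricyclic silyloxy enone
Product: 13 dienyl triflate (C17-OTf, C17=C18, C15=C16)
Conditions: KN(SiMe3)2, THF, −78 °C; then PhNTf2
Reagents that add atoms: N-phenylbis(trifluoromethanesulfonimide), O=S(=O)(N(c1ccccc1)S(=O)(=O)C(F)(F)F)C(F)(F)F
Why: KN(SiMe3)2 removes the more accessible α′ proton at C18 under kinetic control and PhNTf2 traps the cross-conjugated enolate on oxygen (enol triflate formation).

Step 11
Reactants: 13 dienyl triflate
Product: 14 tricyclic diene (C15=C16–C17=C18)
Conditions: Pd(OAc)2 (5 mol%), PPh3, HCO2H, Bu3N, DMF, 60 °C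
Reagents that add atoms: none
Why: Zerovalent palladium inserts into the vinyl C–O bond and formate delivers hydride (reduction of an enol triflate), which turns the C17 ketone into the C17=C18 alkene.

Step 12
Reactants: 14 tricyclic diene
Product: 15 vinyl epoxide (C15–C16 epoxide on the β face, anti to the C14 and C10 methyl groups)
Conditions: mCPBA, NaHCO3, CH2Cl2, −20 °C
Reagents that add atoms: 3-chloroperbenzoic acid, OOC(=O)c1cccc(Cl)c1
Why: The peracid should epoxidise the more electron-rich trisubstituted C15=C16 bond of the diene (Prilezhaev epoxidation) from the β face, opposite to the axial C14 and C10 methyl groups.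

Step 13
Reactants: 15 vinyl epoxide
Product: 17 trans-decalin alcohol (C15-OH equatorial, C16-H as in the target, C17=C18), via β,γ-enone 16 (not isolated)
Conditions: Pd(PPh3)4 (5 mol%), THF, 0 °C to rt; then CeCl3·7H2O, NaBH4, MeOH, −40 °C
Reagents that add atoms: none
Why: Zerovalent palladium should open the vinyl epoxide with inversion to a π-allyl palladium alkoxide that undergoes β-hydride elimination at C15 and returns the hydride to C16 on the palladium face, anti to the former oxygen (isomerisation of a diene monoepoxide to a β,γ-unsaturated ketone), which sets the trans ring fusion, and the Luche reduction then adds hydride to C15 from the β face, anti to the axial C14 methyl group, to give the equatorial alcohol.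

Step 14
Reactants: 17 trans-decalin alcohol
Product: 18 bis(silyl ether) lactone (C13-OTBS, C15-OTBS)
Conditions: TBSOTf, 2,6-lutidine, CH2Cl2, −78 to 0 °C
Reagents that add atoms: tert-butyldimethylsilyl triflate, CC(C)(C)[Si](C)(C)OS(=O)(=O)C(F)(F)F
Why: The silyl triflate silylates the hindered equatorial secondary alcohol under non-epimerising conditions (silyl ether formation).

Step 15
Reactants: 18 bis(silyl ether) lactone
Product: 20 allyl decalin alcohol (C19 allyl, C9 CH2OH), via lactol 19 (not isolated)
Conditions: i-Bu2AlH, CH2Cl2, −78 °C; then Ph3P=CH2 (from Ph3PCH3Br and KOt-Bu), THF, −78 °C to rt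
Reagents that add atoms: methyltriphenylphosphonium bromide, C[P+](c1ccccc1)(c1ccccc1)c1ccccc1.[Br-]
Why: i-Bu2AlH stops at the lactol at −78 °C and the ring-opened hydroxy aldehyde is methylenated by the ylide (Wittig reaction), which turns the tether into the C19 allyl group and frees the C9 alcohol.

Step 16
Reactants: 20 allyl decalin alcohol
Product: 21 decalin aldehyde (C9 aldehyde on quaternary C10)
Conditions: Dess–Martin periodinane, NaHCO3, CH2Cl2, rt
Reagents that add atoms: none
Why: Dess–Martin oxidation of the neopentyl alcohol gives the aldehyde, which has no α-hydrogen and cannot epimerise.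

## Spirotetronate fragment

Step 17
Reactants: 22 (2R,5R)-2-tert-butyl-5-methyl-1,3-dioxolan-4-one
Product: 24 (R)-2-tert-butyl-5-methylene-1,3-dioxolan-4-one, via bromide 23 (not isolated)
Conditions: NBS, AIBN (cat.), CCl4, reflux; then Et3N, CH2Cl2, 0 °C
Reagents that add atoms: none
Why: Radical bromination at the captodative C–H (Wohl–Ziegler) and E2 loss of HBr give the exocyclic alkene, while the acetal stereocentre, the only source of asymmetry for the later cycloaddition, is untouched.

Step 18
Reactants: 25 (E)-2-methylpent-2-enal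
Product: 26 ethyl (2E,4E)-2,4-dimethylhepta-2,4-dienoate
Conditions: triethyl 2-phosphonopropionate, NaH, THF, 0 °C to rt
Reagents that add atoms: triethyl 2-phosphonopropionate, CCOC(=O)C(C)P(=O)(OCC)OCC
Why: Horner–Wadsworth–Emmons olefination with an α-methyl phosphonate should give the (E)-trisubstituted ester, so that the later C23 substituent lies outside the s-cis diene.

Step 19
Reactants: 26 ethyl (2E,4E)-2,4-dimethylhepta-2,4-dienoate
Product: 27 (2E,4E)-2,4-dimethylhepta-2,4-dien-1-ol
Conditions: i-Bu2AlH, CH2Cl2, −78 °C
Reagents that add atoms: none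
Why: i-Bu2AlH reduces the conjugated ester to the allylic alcohol by 1,2-addition.

Step 20
Reactants: 27 (2E,4E)-2,4-dimethylhepta-2,4-dien-1-ol
Product: 28 (2E,4E)-1-bromo-2,4-dimethylhepta-2,4-diene
Conditions: CBr4, PPh3, CH2Cl2, 0 °C
Reagents that add atoms: carbon tetrabromide, BrC(Br)(Br)Br
Why: Appel bromination converts the primary allylic alcohol into the bromide under neutral conditions without allylic transposition.

Step 21
Reactants: 28 (2E,4E)-1-bromo-2,4-dimethylhepta-2,4-diene
Product: 29 (4E,6E)-4,6-dimethylnona-1,4,6-triene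
Conditions: tributyl(vinyl)stannane, Pd2(dba)3 (2.5 mol%), P(2-furyl)3, THF, 50 °C
Reagents that add atoms: tributyl(vinyl)stannane, C=C[Sn](CCCC)(CCCC)CCCC
Why: Stille coupling of the allylic bromide through a π-allyl palladium species joins the vinyl group at the less substituted terminus and gives the skipped triene.

Step 22
Reactants: 29 (4E,6E)-4,6-dimethylnona-1,4,6-triene; 24 (R)-2-tert-butyl-5-methylene-1,3-dioxolan-4-one
Product: 30 spiro dioxolanone cycloadduct (C3, C5 and C24 as in the target; C24 bears methyl and allyl)
Conditions: BHT, toluene, 110 °C, sealed tube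
Reagents that add atoms: none
Why: Thermal Diels–Alder reaction in which the captodative alkene bonds its CH2 (C4) to C3 and its oxygenated carbon (C5) to the disubstituted terminus C24, and addition anti to the tert-butyl group with the lactone carbonyl exo, as is usual for this dienophile, together with the (E,E)-diene geometry sets C3, C5 and C24.

Step 23
Reactants: 30 spiro dioxolanone cycloadduct
Product: 31 2-(trimethylsilyl)ethyl α-hydroxy ester (tertiary alcohol at C5)
Conditions: Me3SiCH2CH2OH (5 equiv), NaH (0.2 equiv), THF, 0 °C to rt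
Reagents that add atoms: 2-(trimethylsilyl)ethanol, C[Si](C)(C)CCO
Why: The alkoxide opens the acylal-type lactone at the carbonyl group (transesterification) and the hemiacetal alkoxide released loses pivalaldehyde, which unveils the tertiary alcohol.

Step 24
Reactants: 31 2-(trimethylsilyl)ethyl α-hydroxy ester
Product: 32 spirotetronate (4-[2-(trimethylsilyl)ethoxy]butenolide, C8-H free)
Conditions: Ph3P=C=C=O, toluene, 110 °C
Reagents that add atoms: (triphenylphosphoranylidene)ketene, O=C=C=P(c1ccccc1)(c1ccccc1)c1ccccc1
Why: The tertiary alcohol adds to the ketene carbon of the cumulated ylide and the resulting ester ylide closes onto the adjacent ester carbonyl (intramolecular Wittig reaction), which gives the 4-alkoxy tetronate directly.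

## Union, macrocyclisation and deprotection

Step 25
Reactants: 32 spirotetronate; 21 decalin aldehyde
Product: 33 coupled carbinol (C8–C9 bond, C9 epimers)
Conditions: 32, LiN(i-Pr)2, THF, −78 °C; then 21, −78 to −40 °C
Reagents that add atoms: none
Why: LiN(i-Pr)2 deprotonates the vinylic C8–H of the 4-alkoxybutenolide and the vinyllithium adds to the non-enolisable aldehyde (1,2-addition), which forms the C8–C9 bond; the carbinol configuration is of no consequence.

Step 26
Reactants: 33 coupled carbinol
Product: 34 acyl tetronate diene (C9 ketone)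
Conditions: Dess–Martin periodinane, NaHCO3, CH2Cl2, rt
Reagents that add atoms: none
Why: Dess–Martin oxidation of the carbinol gives the 3-acyl tetronate and removes the C9 stereocentre.

Step 27
Reactants: 34 acyl tetronate diene
Product: 35 protected macrocycle ((Z)-C21=C22, 11-membered carbocycle)
Conditions: Ru(SIMes)(=CH-C6H4-2-Oi-Pr)(S2C6H2Cl2-3,6) (10 mol%), THF, 40 °C, 1 mM
Reagents that add atoms: none
Why: Ring-closing olefin metathesis of the two allyl groups closes the 11-membered carbocycle, and the dithiolate ruthenium catalyst, which forms the all-syn metallacyclobutane, should deliver the (Z)-C21=C22 alkene under kinetic control.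

Step 28
Reactants: 35 protected macrocycle
Product: 36 CNP0259772.1 (target)
Conditions: Bu4NF, THF, 0 to 45 °C; aqueous NH4Cl
Reagents that add atoms: none
Why: Fluoride cleaves both silyl ethers and fragments the 2-(trimethylsilyl)ethyl vinylogous ester to ethene and the tetronic acid, which is drawn as its exocyclic enol tautomer.

## Compound list

1 | benzoic acid | OC(=O)c1ccccc1 | starting material
2 | 1-methylcyclohexa-2,5-diene-1-carboxylic acid | CC1(C(=O)O)C=CCC=C1 | intermediate
3 | (1-methylcyclohexa-2,5-dien-1-yl)methanol | CC1(CO)C=CCC=C1 | intermediate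
4 | methyl (1-methylcyclohexa-2,5-dien-1-yl)methyl malonate | COC(=O)CC(=O)OCC1(C)C=CCC=C1 | intermediate
5 | methyl (1-methyl-4-oxocyclohexa-2,5-dien-1-yl)methyl malonate | COC(=O)CC(=O)OCC1(C)C=CC(=O)C=C1 | intermediate
6 | cis-fused lactone enone ester (C20 epimers) | O1C[C@@]2(C)C=CC(=O)C[C@H]2C(C(=O)OC)C1=O | intermediate
7 | cis-8a-methyl-4,4a,5,8a-tetrahydro-1H-isochromene-3,6-dione | O1C[C@@]2(C)C=CC(=O)C[C@H]2CC1=O | intermediate
8 | 7-iodo lactone enone | O1C[C@@]2(C)C=C(I)C(=O)C[C@H]2CC1=O | intermediate
9 | (E)-prop-1-enylboronic acid pinacol ester | C/C=C/B1OC(C)(C)C(C)(C)O1 | starting material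
10 | 7-[(E)-prop-1-enyl] lactone enone | O1C[C@@]2(C)C=C(/C=C/C)C(=O)C[C@H]2CC1=O | intermediate
11 | tert-butyldimethyl(vinyloxy)silane | C=CO[Si](C)(C)C(C)(C)C | starting material
12 | tricyclic silyloxy enone | O1C[C@@]2(C)[C@@H]3C[C@H](O[Si](C)(C)C(C)(C)C)[C@H](C)C=C3C(=O)C[C@H]2CC1=O | intermediate
13 | dienyl triflate | O1C[C@@]2(C)[C@@H]3C[C@H](O[Si](C)(C)C(C)(C)C)[C@H](C)C=C3C(OS(=O)(=O)C(F)(F)F)=C[C@H]2CC1=O | intermediate
14 | tricyclic diene | O1C[C@@]2(C)[C@@H]3C[C@H](O[Si](C)(C)C(C)(C)C)[C@H](C)C=C3C=C[C@H]2CC1=O | intermediate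
15 | vinyl epoxide | O1C[C@@]2(C)[C@@H]3C[C@H](O[Si](C)(C)C(C)(C)C)[C@H](C)[C@H]4O[C@@]34C=C[C@H]2CC1=O | intermediate
16 | β,γ-unsaturated C15 ketone | O1C[C@@]2(C)[C@@H]3C[C@H](O[Si](C)(C)C(C)(C)C)[C@H](C)C(=O)[C@H]3C=C[C@H]2CC1=O | intermediate
17 | trans-decalin C15 alcohol | O1C[C@@]2(C)[C@@H]3C[C@H](O[Si](C)(C)C(C)(C)C)[C@H](C)[C@H](O)[C@H]3C=C[C@H]2CC1=O | intermediate
18 | bis(silyl ether) lactone | O1C[C@@]2(C)[C@@H]3C[C@H](O[Si](C)(C)C(C)(C)C)[C@H](C)[C@H](O[Si](C)(C)C(C)(C)C)[C@H]3C=C[C@H]2CC1=O | intermediate
19 | lactol (anomers) | O1C[C@@]2(C)[C@@H]3C[C@H](O[Si](C)(C)C(C)(C)C)[C@H](C)[C@H](O[Si](C)(C)C(C)(C)C)[C@H]3C=C[C@H]2CC1O | intermediate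
20 | allyl decalin alcohol | OC[C@@]1(C)[C@@H]2C[C@H](O[Si](C)(C)C(C)(C)C)[C@H](C)[C@H](O[Si](C)(C)C(C)(C)C)[C@H]2C=C[C@H]1CC=C | intermediate
21 | decalin aldehyde | O=C[C@@]1(C)[C@@H]2C[C@H](O[Si](C)(C)C(C)(C)C)[C@H](C)[C@H](O[Si](C)(C)C(C)(C)C)[C@H]2C=C[C@H]1CC=C | intermediate
22 | (2R,5R)-2-tert-butyl-5-methyl-1,3-dioxolan-4-one | C[C@H]1O[C@@H](C(C)(C)C)OC1=O | starting material
23 | (2S)-5-bromo-2-tert-butyl-5-methyl-1,3-dioxolan-4-one | CC1(Br)O[C@@H](C(C)(C)C)OC1=O | intermediate
24 | (R)-2-tert-butyl-5-methylene-1,3-dioxolan-4-one | C=C1O[C@@H](C(C)(C)C)OC1=O | intermediate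
25 | (E)-2-methylpent-2-enal | CC/C=C(\C)C=O | starting material
26 | ethyl (2E,4E)-2,4-dimethylhepta-2,4-dienoate | CCOC(=O)/C(C)=C/C(C)=C/CC | intermediate
27 | (2E,4E)-2,4-dimethylhepta-2,4-dien-1-ol | OC/C(C)=C/C(C)=C/CC | intermediate
28 | (2E,4E)-1-bromo-2,4-dimethylhepta-2,4-diene | BrC/C(C)=C/C(C)=C/CC | intermediate
29 | (4E,6E)-4,6-dimethylnona-1,4,6-triene | C=CC/C(C)=C/C(C)=C/CC | intermediate
30 | spiro dioxolanone cycloadduct | C=CC[C@]1(C)C=C(C)[C@H](CC)C[C@]12O[C@@H](C(C)(C)C)OC2=O | intermediate
31 | 2-(trimethylsilyl)ethyl α-hydroxy ester | C=CC[C@]1(C)C=C(C)[C@H](CC)C[C@@]1(O)C(=O)OCC[Si](C)(C)C | intermediate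
32 | spirotetronate, 4-[2-(trimethylsilyl)ethoxy] | C=CC[C@]1(C)C=C(C)[C@H](CC)C[C@]12OC(=O)C=C2OCC[Si](C)(C)C | intermediate
33 | coupled carbinol (C9 epimers) | C=CC[C@]1(C)C=C(C)[C@H](CC)C[C@]12OC(=O)C(C(O)[C@@]3(C)[C@@H]4C[C@H](O[Si](C)(C)C(C)(C)C)[C@H](C)[C@H](O[Si](C)(C)C(C)(C)C)[C@H]4C=C[C@H]3CC=C)=C2OCC[Si](C)(C)C | intermediate
34 | acyl tetronate diene | C=CC[C@]1(C)C=C(C)[C@H](CC)C[C@]12OC(=O)C(C(=O)[C@@]3(C)[C@@H]4C[C@H](O[Si](C)(C)C(C)(C)C)[C@H](C)[C@H](O[Si](C)(C)C(C)(C)C)[C@H]4C=C[C@H]3CC=C)=C2OCC[Si](C)(C)C | intermediate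
35 | protected macrocycle | CC[C@@H]1C[C@]23OC(=O)C(C(=O)[C@@]4(C)[C@@H]5C[C@H](O[Si](C)(C)C(C)(C)C)[C@H](C)[C@H](O[Si](C)(C)C(C)(C)C)[C@H]5C=C[C@H]4C/C=C\C[C@]2(C)C=C1C)=C3OCC[Si](C)(C)C | intermediate
36 | CNP0259772.1 | CC[C@@H]1C[C@]23OC(=O)/C(=C(\O)[C@@]4(C)[C@@H]5C[C@H](O)[C@H](C)[C@H](O)[C@H]5C=C[C@H]4C/C=C\C[C@]2(C)C=C1C)C3=O | target

## Step count and risks

Total step count: 28. Longest linear sequence: 20 steps (steps 1–16, then 25–28).

Steps most likely to fail:

1. Step 9 (key cycloaddition). The cycloaddition may be too slow at the hindered C11 terminus, or lose endo or facial control, or be outrun by self-dimerisation of the dienone. The fallback sets out from 10 and comes back at 12, and makes the two bonds one after the other. Compound 10 and 11 with catalytic Me3SiNTf2 in CH2Cl2 at −78 °C should give the Mukaiyama–Michael adduct, the silyl dienol ether aldehyde F1. BF3·OEt2 at −78 °C should then close ring B by an intramolecular vinylogous Mukaiyama aldol reaction at C14 to give the hydroxy enone F2. TBSOTf and 2,6-lutidine return F2 to 12.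

2. Step 13 (epoxide isomerisation and reduction). The palladium hydride may return the hydrogen to C18 instead of C16, which would give the conjugated enone, or the π-allyl intermediate may eliminate to a dienol; the ketone may also epimerise at C14 before reduction. The fallback sets out from 14 and comes back at 18, and uses a tethered hydrosilylation. Bu4NF removes the C13 silyl ether to give the dienol F3. (HMe2Si)2NH converts it into the dimethylsilyl ether F4. Pt2(dvtms)3 should deliver Si–H intramolecularly and syn across C15=C16 from the face of the C13 oxygen to give the oxasilolane F5. Tamao oxidation (H2O2, KF, KHCO3) gives the diol F6, and TBSOTf with 2,6-lutidine converts F6 into 18.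

3. Step 27 (ring-closing metathesis). The ring closure may stall through oligomerisation, or the catalyst may give poor Z selectivity on the rigid ketone. The fallback sets out from 33 and comes back at 35. The more flexible carbinol 33 is cyclised with the second-generation Grubbs catalyst in refluxing CH2Cl2 at high dilution under equilibrating conditions, where the strain of the 11-membered ring should favour the Z alkene, to give the macrocyclic carbinol F7. Dess–Martin oxidation of F7 then gives 35.

Further compounds
F1 | step 9 | silyl dienol ether aldehyde (Mukaiyama–Michael adduct) | O1C[C@@]2(C)[C@H](CC=O)C(/C=C/C)=C(O[Si](C)(C)C(C)(C)C)C[C@H]2CC1=O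
F2 | step 9 | tricyclic hydroxy enone (C13-OH) | O1C[C@@]2(C)[C@@H]3C[C@H](O)[C@H](C)C=C3C(=O)C[C@H]2CC1=O
F3 | step 13 | tricyclic dienol (C13-OH) | O1C[C@@]2(C)[C@@H]3C[C@H](O)[C@H](C)C=C3C=C[C@H]2CC1=O
F4 | step 13 | C13 dimethylsilyl ether of the dienol | O1C[C@@]2(C)[C@@H]3C[C@H](O[SiH](C)C)[C@H](C)C=C3C=C[C@H]2CC1=O
F5 | step 13 | oxasilolane (Si on C15, O on C13) | O1C[C@@]2(C)[C@@H]3C[C@@H]4O[Si](C)(C)[C@@H]([C@H]4C)[C@H]3C=C[C@H]2CC1=O
F6 | step 13 | C13,C15 diol lactone | O1C[C@@]2(C)[C@@H]3C[C@H](O)[C@H](C)[C@H](O)[C@H]3C=C[C@H]2CC1=O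
F7 | step 27 | macrocyclic carbinol (C9 epimers) | CC[C@@H]1C[C@]23OC(=O)C(C(O)[C@@]4(C)[C@@H]5C[C@H](O[Si](C)(C)C(C)(C)C)[C@H](C)[C@H](O[Si](C)(C)C(C)(C)C)[C@H]5C=C[C@H]4C/C=C\C[C@]2(C)C=C1C)=C3OCC[Si](C)(C)C
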